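**Plan**

- Cuts: the C8–C1'' bond of the C-prenyl group (back to a 5-O-prenyl ether by a retro Claisen–Cope relay), both O–prenyl bonds (back to (2S)-pinocembrin) and, last, the C2–C3 bond of ring C.
- Enabling feature: C2 carries H, the phenyl of ring B and O1, so it is the CH2 carbon of a benzyl ether on the C8a oxygen, while C3 lies α to the C4 ketone and can be a diazo (carbene) carbon.
- Forward: ring A is bought as 2,4,6-trihydroxyacetophenone, tri-O-benzylated and converted into the diazo ketone; carbene C–H insertion into an ortho OCH2Ph group forms C2–C3 and closes ring C, ring B being the phenyl of that benzyl group.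
- The two spectator benzyl ethers are then removed, both phenols are prenylated and the 5-O-prenyl group is relayed to C8.
- Stereochemistry: C2 is the only stereocentre; it is set in the insertion by a chiral dirhodium tetracarboxylate that chooses between the enantiotopic benzylic hydrogens, and every later step avoids the basic conditions that open ring C.

Key step: step 3

Assumption: the appropriate enantiomer of Rh2(PTTL)4 is taken to deliver the (2S) configuration at C2; one calibration run of step 3 settles the choice.

**Step 1**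
Reactants: 1 2,4,6-trihydroxyacetophenone; 2 benzyl bromide
Product: 5 1-[2,4,6-tris(benzyloxy)phenyl]ethanone, via 4-O-benzyl ether 3 (not isolated), via 2,4-di-O-benzyl ether 4 (not isolated)
Conditions: BnBr (3.6 equiv), K2CO3 (4.5 equiv), DMF, 70 °C
Reagents that add atoms: benzyl bromide (compound 2), BrCc1ccccc1
Why: Williamson ether synthesis in which carbonate in a dipolar aprotic solvent alkylates the free 4-OH first (3), then one hydrogen-bonded ortho phenol (4) and, with excess bromide and heat, the last one, O-alkylation of the potassium phenoxides in DMF being favoured over C-benzylation of the phloroglucinol ring.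

**Step 2**
Reactants: 5 1-[2,4,6-tris(benzyloxy)phenyl]ethanone
Product: 7 2-diazo-1-[2,4,6-tris(benzyloxy)phenyl]ethanone, via trifluoroacetyl diketone 6 (not isolated)
Conditions: LiN(SiMe3)2, THF, −78 °C; CF3CO2CH2CF3; aq HCl; then 4-acetamidobenzenesulfonyl azide (p-ABSA), Et3N, H2O, MeCN, rt
Reagents that add atoms: 4-acetamidobenzenesulfonyl azide, CC(=O)Nc1ccc(cc1)S(=O)(=O)N=[N+]=[N-] (supplies the N2 unit); 2,2,2-trifluoroethyl trifluoroacetate, O=C(OCC(F)(F)F)C(F)(F)F (supplies the CF3CO group, held only in 6)
Why: Detrifluoroacetylative (deacylative Regitz-type) diazo transfer, in which the acetyl methyl group, the only enolisable position, is C-trifluoroacetylated to the activated 1,3-diketone 6, which adds to the sulfonyl azide and fragments with loss of the N-sulfonyl trifluoroacetamide to leave the terminal diazo ketone.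

**Step 3**
Reactants: 7 2-diazo-1-[2,4,6-tris(benzyloxy)phenyl]ethanone
Product: 8 (2S)-5,7-bis(benzyloxy)-2-phenylchroman-4-one [(2S)-5,7-bis(benzyloxy)flavanone]
Conditions: Rh2(PTTL)4 (dirhodium tetrakis[N-phthaloyl-tert-leucinate], 2 mol%, its enantiomer chosen to give (2S)-8), toluene, 4 Å MS, 0 °C → rt, slow addition of 7
Reagents that add atoms: none
Why: Rh2(PTTL)4 expels N2 from 7 to give an electrophilic rhodium carbene at the future C3, which inserts into a benzylic C–H bond of an ortho OCH2Ph group through a concerted, asynchronous three-centre transition state (hydride transfer to the carbene carbon merging with C–C bond formation) and so forms C2–C3. The closest known reaction type is the intramolecular C–H insertion of 2-alkoxyaryl diazo ketones catalysed by chiral carboxylates of divalent rhodium, which gives 2-substituted chroman-4-ones. Ring C (C3, C4, C4a, C8a, O1, C2) closes as a 1,6-insertion, six-membered because the 1,5-position is the ether oxygen, which has no hydrogen to offer. C2 is the only new stereocentre and is set by the chiral pocket of the four N-phthaloyl-tert-leucinate ligands, which lets only one of the two enantiotopic benzylic hydrogens reach the carbene; the two ortho benzyloxy groups are homotopic, so either gives 8, and the para one is out of reach and becomes the C7 ether. The step needs insertion to outrun attack of the ether oxygen on the carbene (oxonium ylide, then [1,2]-benzyl shift to a 2-benzylbenzofuran-3-one): the C–H bond is doubly activated by oxygen and phenyl, the aryl ether oxygens are poor nucleophiles because their lone pairs are drawn into the ring and the ketone, carboxylate-bound rhodium carbenes favour insertion where copper carbenes favour ylides, and the bulky ligand wall, the non-polar solvent and the low temperature all disfavour the charge-separated ylide path.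

**Step 4**
Reactants: 8 (2S)-5,7-bis(benzyloxy)-2-phenylchroman-4-one
Product: 11 (2S)-pinocembrin [(2S)-5,7-dihydroxy-2-phenylchroman-4-one], via 7-O-benzyl ether 9 (not isolated), via 5-O-benzyl ether 10 (not isolated)
Conditions: H2 (1 atm), 10% Pd/C, EtOAc–THF, rt
Reagents that add atoms: none
Why: Heterogeneous palladium-catalysed hydrogenolysis of the two primary aryl benzyl ethers (in either order, through 9 or 10), which should be cleaved faster than the hindered secondary benzylic C2–O1 bond or the C4 ketone when hydrogen uptake is stopped at two equivalents, in a neutral medium that cannot open ring C and so leaves C2 intact.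

**Step 5**
Reactants: 11 (2S)-pinocembrin; 12 3-methylbut-2-en-1-ol (prenyl alcohol)
Product: 14 (2S)-5,7-bis[(3-methylbut-2-en-1-yl)oxy]-2-phenylchroman-4-one [(2S)-5,7-bis(prenyloxy)flavanone], via 7-O-prenylpinocembrin 13 (not isolated)
Conditions: prenyl alcohol (3 equiv), PPh3 (3 equiv), DIAD (3 equiv), THF, 0 °C → rt
Reagents that add atoms: 3-methylbut-2-en-1-ol (compound 12), CC(C)=CCO
Why: Double Mitsunobu etherification in which the acidic 7-OH is alkylated first (13) and the hydrogen-bonded 5-OH follows with the excess reagents, as is known for chelated ortho-acyl phenols with prenyl alcohol, while the absence of strong base avoids retro-oxa-Michael opening of ring C and thus racemisation at C2.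

**Step 6**
Reactants: 14 (2S)-5,7-bis(prenyloxy)flavanone
Product: 17 (2S)-5-hydroxy-8-(3-methylbut-2-en-1-yl)-7-[(3-methylbut-2-en-1-yl)oxy]-2-phenylchroman-4-one (CNP0292726.1), via ortho-dienone 15 (not isolated), via para-dienone 16 (not isolated)
Conditions: Eu(fod)3 (10 mol%), CHCl3, 60 °C
Reagents that add atoms: none
Why: Eu(fod)3-catalysed tandem aromatic Claisen–Cope (para-Claisen) rearrangement, in which chelation of trivalent europium between the C4 carbonyl and the C5 ether oxygen activates only that prenyl ether for the [3,3] shift to C6 (15), a second [3,3] (Cope) shift carries the group on to C8 as a linear prenyl unit (16) and enolisation restores the chelated 5-OH phenol, while the unchelated 7-O-prenyl ether would need a far higher temperature to rearrange and C2 is not involved.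

**Compound list**

1 | 2,4,6-trihydroxyacetophenone | CC(=O)c1c(O)cc(O)cc1O | starting material
2 | benzyl bromide | BrCc1ccccc1 | starting material
3 | 1-[4-(benzyloxy)-2,6-dihydroxyphenyl]ethanone (transient in step 1) | CC(=O)c1c(O)cc(OCc2ccccc2)cc1O | intermediate
4 | 1-[2,4-bis(benzyloxy)-6-hydroxyphenyl]ethanone (transient in step 1) | CC(=O)c1c(O)cc(OCc2ccccc2)cc1OCc1ccccc1 | intermediate
5 | 1-[2,4,6-tris(benzyloxy)phenyl]ethanone | CC(=O)c1c(OCc2ccccc2)cc(OCc2ccccc2)cc1OCc1ccccc1 | intermediate
6 | 4,4,4-trifluoro-1-[2,4,6-tris(benzyloxy)phenyl]butane-1,3-dione (transient in step 2) | O=C(CC(=O)C(F)(F)F)c1c(OCc2ccccc2)cc(OCc2ccccc2)cc1OCc1ccccc1 | intermediate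
7 | 2-diazo-1-[2,4,6-tris(benzyloxy)phenyl]ethanone | [N-]=[N+]=CC(=O)c1c(OCc2ccccc2)cc(OCc2ccccc2)cc1OCc1ccccc1 | intermediate
8 | (2S)-5,7-bis(benzyloxy)-2-phenylchroman-4-one | O=C1C[C@@H](c2ccccc2)Oc2cc(OCc3ccccc3)cc(OCc3ccccc3)c12 | intermediate
9 | (2S)-7-(benzyloxy)-5-hydroxy-2-phenylchroman-4-one (transient in step 4) | O=C1C[C@@H](c2ccccc2)Oc2cc(OCc3ccccc3)cc(O)c12 | intermediate
10 | (2S)-5-(benzyloxy)-7-hydroxy-2-phenylchroman-4-one (transient in step 4) | O=C1C[C@@H](c2ccccc2)Oc2cc(O)cc(OCc3ccccc3)c12 | intermediate
11 | (2S)-pinocembrin, (2S)-5,7-dihydroxy-2-phenylchroman-4-one | O=C1C[C@@H](c2ccccc2)Oc2cc(O)cc(O)c12 | intermediate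
12 | 3-methylbut-2-en-1-ol (prenyl alcohol) | CC(C)=CCO | starting material
13 | (2S)-5-hydroxy-7-[(3-methylbut-2-en-1-yl)oxy]-2-phenylchroman-4-one (transient in step 5) | O=C1C[C@@H](c2ccccc2)Oc2cc(OCC=C(C)C)cc(O)c12 | intermediate
14 | (2S)-5,7-bis[(3-methylbut-2-en-1-yl)oxy]-2-phenylchroman-4-one | O=C1C[C@@H](c2ccccc2)Oc2cc(OCC=C(C)C)cc(OCC=C(C)C)c12 | intermediate
15 | (2S)-6-(2-methylbut-3-en-2-yl)-7-[(3-methylbut-2-en-1-yl)oxy]-2-phenyl-2,3-dihydro-4H-chromene-4,5(6H)-dione, ortho-dienone, C6 unassigned (transient in step 6) | O=C1C(C(C)(C)C=C)C(OCC=C(C)C)=CC2=C1C(=O)C[C@@H](c1ccccc1)O2 | intermediate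
16 | (2S)-8-(3-methylbut-2-en-1-yl)-7-[(3-methylbut-2-en-1-yl)oxy]-2-phenyl-2,3-dihydro-4H-chromene-4,5(8H)-dione, para-dienone, C8 unassigned (transient in step 6) | O=C1C=C(OCC=C(C)C)C(CC=C(C)C)C2=C1C(=O)C[C@@H](c1ccccc1)O2 | intermediate
17 | (2S)-5-hydroxy-8-(3-methylbut-2-en-1-yl)-7-[(3-methylbut-2-en-1-yl)oxy]-2-phenylchroman-4-one (CNP0292726.1) | CC(C)=CCOc1cc(O)c2c(c1CC=C(C)C)O[C@H](c1ccccc1)CC2=O | target

**Step count**

Total steps: 6. Longest linear sequence: 6 steps (1 → 5 → 7 → 8 → 11 → 14 → 17).

**Steps most likely to fail**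

Step 3. The carbene may be diverted into oxonium ylide formation and [1,2]-benzyl migration, or the catalyst may discriminate poorly between the two enantiotopic benzylic hydrogens. A modest enantiomeric excess should be correctable by recrystallising 8 or 11. If the insertion itself cannot be made to dominate, the fallback sets out from 1 and comes back at 8, closing ring C first and setting C2 by forming the C2–phenyl bond instead. Benzylation of 1 with two equivalents of 2 (K2CO3, acetone, reflux) is stopped at 1-[2,4-bis(benzyloxy)-6-hydroxyphenyl]ethanone 4, now isolated. Condensation with N,N-dimethylformamide dimethyl acetal gives the enaminone (E)-1-[2,4-bis(benzyloxy)-6-hydroxyphenyl]-3-(dimethylamino)prop-2-en-1-one F1. Acid (HCl, CH2Cl2) closes it to 5,7-bis(benzyloxy)-4H-chromen-4-one F2. Asymmetric conjugate addition of PhB(OH)2 under Pd(OCOCF3)2 with the t-BuPyOx enantiomer that leads to the (2S) series (NH4PF6, H2O, ClCH2CH2Cl, 60 °C), a known route to flavanones from chromones, then gives 8.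

Step 6. The ortho-dienone may enolise before the Cope shift and leave a 1,1-dimethylallyl group at C6, the second prenyl ether may take part, or Lewis-acid-induced opening and reclosure of ring C may erode C2. The fallback sets out from 11 and comes back at 17; it puts the C-prenyl group in before the 7-O-prenyl ether exists. Selective acetylation of the free 7-OH (Ac2O, 1 equiv, pyridine, 0 °C) gives (2S)-7-acetoxy-5-hydroxy-2-phenylchroman-4-one F3. Mitsunobu etherification of the chelated 5-OH with 12 gives (2S)-7-acetoxy-5-[(3-methylbut-2-en-1-yl)oxy]-2-phenylchroman-4-one F4. Eu(fod)3 in CHCl3 then runs the Claisen–Cope relay on the pattern for which it is best established (a single prenyl ether beside an electron-poor 7-O-acyl group), through the acetoxy ortho-dienone F5 and the acetoxy para-dienone F6 to (2S)-7-acetoxy-5-hydroxy-8-(3-methylbut-2-en-1-yl)-2-phenylchroman-4-one F7. Neutral methanolysis (NH4OAc, MeOH, rt) gives (2S)-5,7-dihydroxy-8-(3-methylbut-2-en-1-yl)-2-phenylchroman-4-one F8. A Mitsunobu reaction with one equivalent of 12, which reaches only the unchelated 7-OH, gives 17.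

Step 5. The activated prenyl oxyphosphonium may ionise or eliminate faster than the hindered, hydrogen-bonded 5-OH attacks it, so that the reaction stalls at the mono-ether or gives C-alkylation. The fallback sets out from 11 and comes back at 14; it builds the second prenyl ether by olefin metathesis instead of by direct prenyl transfer. A Mitsunobu reaction with one equivalent of 12 gives 13, now isolated. A second Mitsunobu reaction with allyl alcohol, a primary non-ionising partner known to etherify chelated flavonoid 5-OH groups cleanly, gives (2S)-5-(allyloxy)-7-[(3-methylbut-2-en-1-yl)oxy]-2-phenylchroman-4-one F9. Cross-metathesis with 2-methylbut-2-ene (second-generation Grubbs catalyst, CH2Cl2, 40 °C) converts the allyl ether into the prenyl ether and gives 14.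

**Further compounds**

F1 | step 3 | (E)-1-[2,4-bis(benzyloxy)-6-hydroxyphenyl]-3-(dimethylamino)prop-2-en-1-one | CN(C)/C=C/C(=O)c1c(O)cc(OCc2ccccc2)cc1OCc1ccccc1
F2 | step 3 | 5,7-bis(benzyloxy)-4H-chromen-4-one | O=c1ccoc2cc(OCc3ccccc3)cc(OCc3ccccc3)c12
F3 | step 6 | (2S)-7-acetoxy-5-hydroxy-2-phenylchroman-4-one | O=C1C[C@@H](c2ccccc2)Oc2cc(OC(C)=O)cc(O)c12
F4 | step 6 | (2S)-7-acetoxy-5-[(3-methylbut-2-en-1-yl)oxy]-2-phenylchroman-4-one | O=C1C[C@@H](c2ccccc2)Oc2cc(OC(C)=O)cc(OCC=C(C)C)c12
F5 | step 6 | (2S)-7-acetoxy-6-(2-methylbut-3-en-2-yl)-2-phenyl-2,3-dihydro-4H-chromene-4,5(6H)-dione (acetoxy ortho-dienone) | O=C1C(C(C)(C)C=C)C(OC(C)=O)=CC2=C1C(=O)C[C@@H](c1ccccc1)O2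
F6 | step 6 | (2S)-7-acetoxy-8-(3-methylbut-2-en-1-yl)-2-phenyl-2,3-dihydro-4H-chromene-4,5(8H)-dione (acetoxy para-dienone) | O=C1C=C(OC(C)=O)C(CC=C(C)C)C2=C1C(=O)C[C@@H](c1ccccc1)O2
F7 | step 6 | (2S)-7-acetoxy-5-hydroxy-8-(3-methylbut-2-en-1-yl)-2-phenylchroman-4-one | O=C1C[C@@H](c2ccccc2)Oc2c(CC=C(C)C)c(OC(C)=O)cc(O)c12
F8 | step 6 | (2S)-5,7-dihydroxy-8-(3-methylbut-2-en-1-yl)-2-phenylchroman-4-one | O=C1C[C@@H](c2ccccc2)Oc2c(CC=C(C)C)c(O)cc(O)c12
F9 | step 5 | (2S)-5-(allyloxy)-7-[(3-methylbut-2-en-1-yl)oxy]-2-phenylchroman-4-one | O=C1C[C@@H](c2ccccc2)Oc2cc(OCC=C(C)C)cc(OCC=C)c12
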